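We start from amounts: each flask holds 1.00 equiv of first nucleophile and 0.950 equiv of second nucleophile per substrate. Once substrate is gone and the whole charge of second nucleophile is in the flask, c(target) exceeds c(second nucleophile) + c(dormant form) by just 0.0250 M.

all flasks: first nucleophile 1.00 equiv; time 5.0 h

|  | substrate | second nucleophile | remark |
|---|---|---|---|
| teal | 0.50 M | 0.950 equiv (fed, over 3.0 h) | all else is in the flask from the start; the feed brings no volume worth counting |
| ochre | 0.50 M (fed, over 3.0 h) | 0.950 equiv | all else is in the flask from the start; the feed brings no volume worth counting |
| red | 0.50 M | 0.950 equiv | everything together at the start |
| blue | 0.50 M (fed, over 20 min) | 0.950 equiv | all else is in the flask from the start; the feed brings no volume worth counting |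

- the best flask by amount of target, in percent of the substrate charged; "all alike" if 1.5 percentage points covers them all (teal / ochre / red / blue / all alike)
- amount of target at the end, in percent of the substrate charged, teal
- amount of target at the end, in percent of the substrate charged, ochre
- amount of target at the end, in percent of the substrate charged, red
- amount of target at the end, in percent of the substrate charged, blue

    second nucleophile ⇌ dormant form (K1 = 2.14, k1 = 3.69 × 10⁻⁴ /s)
    substrate → intermediate (k2 = 0.00818 /s)
    second nucleophile + intermediate → other capture product (k3 = 0.783 /M/s)
    second nucleophile + target → over-reaction product (k4 = 0.00135 /M/s)
    first nucleophile + intermediate → target (k5 = 2.02 /M/s)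

We follow red in slow motion. In the first instants, substrate's half-life of 1.4 min is shorter than the 0.52 h of second nucleophile going dormant, so the first intermediate meets both nucleophiles at their charges. The selectivity factor k5/k3, 2.58, weighted by the charges, sends 73.1 % of that first intermediate to target. First nucleophile is used faster than second at the opening, so this opening split, carried over the whole substrate, gives a rough and high estimate of c(target), about 0.365 M.

In the middle, free second nucleophile has two exits, and control crosses where k4·c(target) equals k1, at 0.273 M. Red starts above this crossing, but target falls below it and the pool then approaches its equilibrium, with a free share of 1/(1+K1).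

For the end, we set the pool equal to c(target). The loss becomes second order, and 1/c(target) grows by the erosion dose, k4·t/(1+K1), which is 7.74 /M over the run. Red then ends near 19.1 %.

Blue, with its target younger on average by half the feed time, ends near 19.6 %. For teal we take nearly clean capture and the dose 5.42 /M, which gives 27.0 %.

Ochre's pool has 3.0 h to go dormant, against a half-life of 0.52 h. Teal's fresh nucleophile instead meets target above the crossing. So we put ochre first, above 27.0 %.

The forecast names teal, with 32 % for teal, 29 % for ochre, 23 % for red and 24 % for blue, holding that “slow over-reaction erodes target in every flask”; its first place differs from ours.

The simulation gives ochre as best, with teal 29.5 %, ochre 34.6 %, red 21.6 % and blue 24.0 %.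

In red, target's half-life by over-reaction was 0.37 h at 0.0236 h and 6.5 h at 5.00 h, much longer, and 64 % of that step's turnover lay behind it at 1.00 h. The erosion dose left 19.1 % in red, against 21.6 % in the flask. For the red recipe at 0.30 M of substrate, the same dose leaves 27.1 %, and that flask holds 28.2 %.

The numbers of this flask come from no measurement; the run is a simulation.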